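The plan cuts the C1–C10 bond of ring A. It exploits the fact that quaternary C10, at the fusion of rings A and B, holds the C20 carboxyl on the H5 face, trans to C19 on C4, and that C3 lies three ring bonds away. C20 can therefore be tied to O–C3 as a δ-lactone bearing a vinyl group (C2=C1). One Ireland–Claisen shift of its silyl ketene acetal then forms C1–C10, closes ring A, sets C10 and releases the C20 acid. The precursor, a 3-vinyl lactone cis-fused to ring B, is cut out of gibberellic acid, which already supplies rings B, C, D and C3, C4, C5, C6, C8, C9, C13.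

Key step: step 9

Assumption: the target is made exactly as drawn (C20 on the H5 face of C10); target numbering is used for every compound (the former C1 of 1 ends as C20 and a new C1 comes from the ylide); fermentation-derived gibberellic acid is taken as a commercial chiral starting material.

Step 1
Reactants: 1 gibberellic acid (GA3)
Product: 2 GA3 7-methyl ester
Conditions: TMSCHN2 (hexanes), toluene–MeOH, 0 °C
Reagents that add atoms: (trimethylsilyl)diazomethane, C[Si](C)(C)C=[N+]=[N-]
Why: Diazoalkane O-methylation esterifies the hindered C7 acid under neutral conditions, so the base-labile allylic lactone and β-hydroxy lactone units of ring A and all stereocentres of 1 (C3, C4, C5, C6, C8, C9, C13) are carried on unchanged.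

Step 2
Reactants: 2 GA3 7-methyl ester
Product: 4 3-O-TES-13-O-TBS GA3 methyl ester, via 3-O-TES ether 3 (not isolated)
Conditions: TESOTf (1.05 equiv), 2,6-lutidine, CH2Cl2, −78 °C; then TBSOTf, −78 → 0 °C
Reagents that add atoms: triethylsilyl triflate, CC[Si](CC)(CC)OS(=O)(=O)C(F)(F)F; tert-butyldimethylsilyl triflate, CC(C)(C)[Si](C)(C)OS(=O)(=O)C(F)(F)F
Why: Sequential silyl triflate etherification uses the large rate gap between the secondary allylic C3 hydroxyl and the tertiary bridgehead C13 hydroxyl, giving an acid-labile TES ether at O3 and a robust TBS ether at O13 that later blocks acyloin and Wagner–Meerwein shifts of rings C and D.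

Step 3
Reactants: 4 3-O-TES-13-O-TBS GA3 methyl ester
Product: 6 20→3 lactol 2-aldehyde 16-ketone (19→10 γ-lactone kept), via seco-dialdehyde 5 (not isolated)
Conditions: O3, CH2Cl2, −78 °C; PPh3, → rt; then AcOH–THF–H2O, rt
Reagents that add atoms: ozone, [O-][O+]=O
Why: Ozonolysis with reductive work-up cleaves C16=C17 to the ketone and the ring A alkene to two formyl groups, and once aqueous acid has removed the TES group the C3 hydroxyl can close a six-membered lactol only onto the formyl carbon held by C10 (the future C20), which tells the two aldehydes apart without touching a stereocentre (the lactol carbon is an inconsequential anomer mixture).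

Step 4
Reactants: 6 20→3 lactol 2-aldehyde 16-ketone
Product: 7 bis-lactone 2-aldehyde 16-ketone
Conditions: Dess–Martin periodinane, CH2Cl2, 0 °C → rt
Reagents that add atoms: none
Why: Dess–Martin oxidation takes the lactol to the δ-lactone while the anhydrous aldehyde, the ketone, the γ-lactone and the silyl ether are inert, and the planar C10–C20(=O)–O–C3 unit occupies the place of the former C10–C=C–C3 unit of ring A, so no strain is added.

Step 5
Reactants: 7 bis-lactone 2-aldehyde 16-ketone
Product: 8 3-vinyl bis-lactone 16-ketone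
Conditions: Ph3PCH3Br, KN(SiMe3)2, THF, 0 °C; about 1.1 equiv of the ylide added to 7, −78 → −20 °C
Reagents that add atoms: methyltriphenylphosphonium bromide, C[P+](c1ccccc1)(c1ccccc1)c1ccccc1.[Br-]
Why: Wittig methylenation with about one equivalent of the unstabilised ylide at low temperature reacts at the aldehyde far faster than at the hindered C16 ketone or the lactones and brings in C1, and C3 is safe because its formyl group already sits in the pseudo-equatorial, thermodynamically preferred position.

Step 6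
Reactants: 8 3-vinyl bis-lactone 16-ketone
Product: 9 3-vinyl bis-lactone 16-dioxolane
Conditions: TMSOCH2CH2OTMS, TMSOTf (cat.), CH2Cl2, −78 → −20 °C
Reagents that add atoms: 1,2-bis(trimethylsilyloxy)ethane, C[Si](C)(C)OCCO[Si](C)(C)C
Why: Aprotic ketalisation with the bis-silylated glycol under TMSOTf catalysis masks the C16 ketone against SmI2, amide base and hydrogenation without water or strong protic acid, the O13 silyl ether excluding an acyloin shift.

Step 7
Reactants: 9 3-vinyl bis-lactone 16-dioxolane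
Product: 10 3-vinyl 20→3 lactone 19-oic acid (10β-H, cis-fused to ring B)
Conditions: SmI2 (excess), THF–HMPA, t-BuOH, −78 °C, slow addition of 9; cold dilute HCl work-up
Reagents that add atoms: none
Why: In this SmI2–HMPA α-deoxygenation of an α-acyloxy ester, electron transfer to either carbonyl flanking the C10–O bond expels the C19 carboxylate, a second electron gives the trivalent samarium enolate, and t-BuOH protonates C10 from the open β face (the α face is covered by the released carboxylate and C11) to give the cis-fused lactone, a centre that step 9 erases anyway, while slow addition to excess reagent keeps the C10 radical too short-lived to add to the vinyl group.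

Step 8
Reactants: 10 3-vinyl 20→3 lactone 19-oic acid
Product: 11 3-vinyl 20→3 lactone 19-TMSE ester (Claisen precursor)
Conditions: TMSCH2CH2OH, PPh3, DIAD, THF, 0 °C → rt
Reagents that add atoms: 2-(trimethylsilyl)ethanol, C[Si](C)(C)CCO
Why: Mitsunobu esterification alkylates the carboxylate oxygen at the primary carbon of the activated alcohol, so the neopentyl-type hindrance of C19 does not matter and the neutral medium leaves C10 and the vinyl lactone alone.

Step 9
Reactants: 11 3-vinyl 20→3 lactone 19-TMSE ester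
Product: 14 tetracyclic 2-ene 20-oic acid, via cyclic TBS ketene acetal 12 (not isolated), via TBS ester 13 (not isolated)
Conditions: TBSCl, then KN(SiMe3)2 added last, THF–DMPU, −78 °C; solvent change to toluene, 110 °C; AcOH–THF–H2O, rt
Reagents that add atoms: tert-butyldimethylsilyl chloride, CC(C)(C)[Si](C)(C)Cl (held in 12 and 13, lost again on work-up)
Why: KN(SiMe3)2 removes H10, which as a lactone α-proton on the open β face is several pK units more acidic and far more exposed than H6 of the C7 methyl ester next to quaternary C8, and the TBSCl already present traps the enolate on oxygen as ketene acetal 12. On heating, 12 undergoes a concerted suprafacial [3,3] shift, the known Ireland–Claisen rearrangement of alkenyl lactones (lactone-to-carbocycle ring contraction), in which C1 bonds to C10 while C3–O breaks and C2=C3 forms. Ring A closes as a six-membered carbocycle in a sigmatropic mode through a boat, bicyclo[2.2.2]octane-like transition state that the lactone ring imposes, no chair being geometrically possible. The only new stereocentre, quaternary C10, is set by chirality transfer from C3: the vinyl group lies on the α face of the lactone (syn to C6, anti to H5), so C1 arrives on that face and C20 is pushed to the H5 face, trans to C19. The step needs site-selective enolisation (C10 over C6) and O- over C-silylation; quaternary C4 rules out enolisation of the C19 ester and β-elimination of the C3–O bond, and internal trapping keeps the enolate lifetime short. Mild aqueous acid then cleaves silyl ester 13 to acid 14 and leaves the ketal, the TBS ether and both carbon esters in place.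

Step 10
Reactants: 14 tetracyclic 2-ene 20-oic acid
Product: 15 saturated ring A 20-oic acid
Conditions: H2 (1 atm), Pd/C (10 wt %), EtOAc, rt
Reagents that add atoms: none
Why: Heterogeneous catalytic hydrogenation saturates the only C=C bond (cis-disubstituted C2=C3), creates no stereocentre and is the reason C16 is still a ketal and not yet a methylene group.

Step 11
Reactants: 15 saturated ring A 20-oic acid
Product: 16 16-ketone 20-oic acid
Conditions: TsOH·H2O (cat.), acetone–H2O, 50 °C
Reagents that add atoms: water, O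
Why: Acid-catalysed ketal hydrolysis frees the C16 ketone, the tertiary TBS ether and the TMSE and methyl esters tolerating catalytic TsOH, and the retained O13 silyl group keeps the α-oxy ketone from acyloin rearrangement.

Step 12
Reactants: 16 16-ketone 20-oic acid
Product: 17 16-methylene 13-O-TBS 19-TMSE 20-oic acid
Conditions: Ph3PCH3Br (excess), KOt-Bu, THF, rt → 50 °C; aq. citric acid work-up
Reagents that add atoms: methyltriphenylphosphonium bromide, C[P+](c1ccccc1)(c1ccccc1)c1ccccc1.[Br-]
Why: Wittig methylenation with excess ylide (one equivalent is spent on the C20 acid) converts the non-epimerisable bridged ketone into the C16 exocyclic alkene, the hindered esters being inert and H6 already in its thermodynamically preferred orientation.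

Step 13
Reactants: 17 16-methylene 13-O-TBS 19-TMSE 20-oic acid
Product: 18 target CNP0285449.1
Conditions: TBAF (excess), THF, 50 °C; brief cold dilute HCl to pH 3, EtOAc extraction
Reagents that add atoms: none
Why: Fluoride-induced desilylation cleaves the O13 TBS ether and triggers β-elimination of the TMSE ester in one operation, which avoids the acid-promoted rearrangement of the 13-hydroxy-16-ene unit and leaves the hindered C7 methyl ester intact.

Compound list
1 | gibberellic acid (GA3) | C=C1C[C@]23C[C@@]1(O)CC[C@H]2[C@]14C=C[C@H](O)[C@@](C)(C(=O)O4)[C@H]1[C@@H]3C(=O)O | starting material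
2 | GA3 7-methyl ester | C=C1C[C@]23C[C@@]1(O)CC[C@H]2[C@]14C=C[C@H](O)[C@@](C)(C(=O)O4)[C@H]1[C@@H]3C(=O)OC | intermediate
3 | 3-O-triethylsilyl GA3 methyl ester (not isolated) | C=C1C[C@]23C[C@@]1(O)CC[C@H]2[C@]14C=C[C@H](O[Si](CC)(CC)CC)[C@@](C)(C(=O)O4)[C@H]1[C@@H]3C(=O)OC | intermediate
4 | 3-O-triethylsilyl-13-O-tert-butyldimethylsilyl GA3 methyl ester | C=C1C[C@]23C[C@@]1(O[Si](C)(C)C(C)(C)C)CC[C@H]2[C@]14C=C[C@H](O[Si](CC)(CC)CC)[C@@](C)(C(=O)O4)[C@H]1[C@@H]3C(=O)OC | intermediate
5 | ring A seco-dialdehyde, 16-ketone, 3-O-TES, 19→10 γ-lactone (not isolated) | O=C1C[C@]23C[C@@]1(O[Si](C)(C)C(C)(C)C)CC[C@H]2[C@@]1(C=O)OC(=O)[C@](C)([C@H](C=O)O[Si](CC)(CC)CC)[C@H]1[C@@H]3C(=O)OC | intermediate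
6 | 20→3 lactol (anomer mixture), 2-aldehyde, 16-ketone, 19→10 γ-lactone | O=C1C[C@]23C[C@@]1(O[Si](C)(C)C(C)(C)C)CC[C@H]2[C@]14C(O)O[C@@H](C=O)[C@@](C)(C(=O)O4)[C@H]1[C@@H]3C(=O)OC | intermediate
7 | bis-lactone (20→3 δ, 19→10 γ), 2-aldehyde, 16-ketone | O=C1C[C@]23C[C@@]1(O[Si](C)(C)C(C)(C)C)CC[C@H]2[C@]14C(=O)O[C@@H](C=O)[C@@](C)(C(=O)O4)[C@H]1[C@@H]3C(=O)OC | intermediate
8 | 3-vinyl bis-lactone, 16-ketone | O=C1C[C@]23C[C@@]1(O[Si](C)(C)C(C)(C)C)CC[C@H]2[C@]14C(=O)O[C@@H](C=C)[C@@](C)(C(=O)O4)[C@H]1[C@@H]3C(=O)OC | intermediate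
9 | 3-vinyl bis-lactone, 16-dioxolane | C12(OCCO1)C[C@]34C[C@@]2(O[Si](C)(C)C(C)(C)C)CC[C@H]3[C@]15C(=O)O[C@@H](C=C)[C@@](C)(C(=O)O5)[C@H]1[C@@H]4C(=O)OC | intermediate
10 | 3-vinyl 20→3 δ-lactone cis-fused to ring B (10β-H), free 19-oic acid | C12(OCCO1)C[C@]34C[C@@]2(O[Si](C)(C)C(C)(C)C)CC[C@H]3[C@H]1C(=O)O[C@@H](C=C)[C@@](C)(C(=O)O)[C@H]1[C@@H]4C(=O)OC | intermediate
11 | 3-vinyl 20→3 δ-lactone, 19-TMSE ester (Claisen precursor) | C12(OCCO1)C[C@]34C[C@@]2(O[Si](C)(C)C(C)(C)C)CC[C@H]3[C@H]1C(=O)O[C@@H](C=C)[C@@](C)(C(=O)OCC[Si](C)(C)C)[C@H]1[C@@H]4C(=O)OC | intermediate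
12 | cyclic TBS ketene acetal, C10=C20 (not isolated) | C12(OCCO1)C[C@]34C[C@@]2(O[Si](C)(C)C(C)(C)C)CC[C@H]3C1=C(O[Si](C)(C)C(C)(C)C)O[C@@H](C=C)[C@@](C)(C(=O)OCC[Si](C)(C)C)[C@H]1[C@@H]4C(=O)OC | intermediate
13 | rearranged tetracycle, C20 TBS ester (not isolated) | C12(OCCO1)C[C@]34C[C@@]2(O[Si](C)(C)C(C)(C)C)CC[C@H]3[C@@]1(C(=O)O[Si](C)(C)C(C)(C)C)CC=C[C@@](C)(C(=O)OCC[Si](C)(C)C)[C@H]1[C@@H]4C(=O)OC | intermediate
14 | tetracycle, ring A 2-ene, free C20 acid (Claisen product) | C12(OCCO1)C[C@]34C[C@@]2(O[Si](C)(C)C(C)(C)C)CC[C@H]3[C@@]1(C(=O)O)CC=C[C@@](C)(C(=O)OCC[Si](C)(C)C)[C@H]1[C@@H]4C(=O)OC | intermediate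
15 | tetracycle, saturated ring A, free C20 acid | C12(OCCO1)C[C@]34C[C@@]2(O[Si](C)(C)C(C)(C)C)CC[C@H]3[C@@]1(C(=O)O)CCC[C@@](C)(C(=O)OCC[Si](C)(C)C)[C@H]1[C@@H]4C(=O)OC | intermediate
16 | 16-ketone, 13-O-TBS, 19-TMSE ester, C20 acid | O=C1C[C@]23C[C@@]1(O[Si](C)(C)C(C)(C)C)CC[C@H]2[C@@]1(C(=O)O)CCC[C@@](C)(C(=O)OCC[Si](C)(C)C)[C@H]1[C@@H]3C(=O)OC | intermediate
17 | 16-methylene, 13-O-TBS, 19-TMSE ester, C20 acid | C=C1C[C@]23C[C@@]1(O[Si](C)(C)C(C)(C)C)CC[C@H]2[C@@]1(C(=O)O)CCC[C@@](C)(C(=O)OCC[Si](C)(C)C)[C@H]1[C@@H]3C(=O)OC | intermediate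
18 | CNP0285449.1 | C=C1C[C@]23C[C@@]1(O)CC[C@H]2[C@@]1(C(=O)O)CCC[C@@](C)(C(=O)O)[C@H]1[C@@H]3C(=O)OC | target

Total step count: 13. Longest linear sequence: 13 (fully linear from 1).

Steps most likely to fail

Step 9. Removal of H10 may be slow or may compete with removal of H6. The enolate may also decay before it is silylated, or the ketene acetal may decompose before the strained boat is reached. The fallback sets out from 9 and comes back at 18. The enolate is made without base, and only at C10, by running the reductive C10–O cleavage with no proton donor and with TBSCl present (SmI2, THF–HMPA, −78 °C); this is a Reformatsky–Claisen-type entry. Both samarium–oxygen bonds are silylated to the bis-silylated ketene acetal F1. Heating in toluene gives the bis(silyl ester) F2, and aqueous AcOH then gives the ene diacid F3. Hydrogenation over Pd/C gives the saturated diacid F4. TsOH in wet acetone gives the keto diacid F5, excess Ph3P=CH2 gives the methylene diacid F6, and TBAF gives 18.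

Step 7. After loss of the carboxylate, the tertiary C10 radical may add to the vinyl group, or the allylic C3–O bond may be cleaved before the second electron arrives. The fallback sets out from 4 and comes back at 11. It breaks the C10–O bond while that bond is still allylic and before any vinyl lactone exists. Pd2(dba)3/PBu3 with HCO2H–NEt3 (formate hydrogenolysis after Tsuji–Trost-type ionisation) places palladium on the β face, anti to the leaving oxygen. Hydride is then delivered from that face to the more substituted terminus C10, giving the 10β-H ring A ene 19-oic acid F7. Mitsunobu esterification gives its TMSE ester F8. Ozonolysis with PPh3 gives the seco-dialdehyde ketone F9, and aqueous AcOH gives the lactol aldehyde F10. Dess–Martin oxidation gives the lactone aldehyde F11, and Wittig methylenation gives the vinyl lactone ketone F12. Ketalisation as in step 6 gives 11.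

Step 3. Ozone may over-oxidise aldehyde or silyl ether carbinol C–H bonds, or it may attack the electron-poor ring A alkene incompletely. The fallback sets out from 4 and comes back at 5. The cleavage is split into osmylation and glycol fission. OsO4 (cat.) with NMO in aqueous acetone dihydroxylates both alkenes to the bis-diol F13, whose new carbinol configurations are immaterial. NaIO4 cleaves both glycols to 5, which is carried on with aqueous AcOH as in step 3.

Further compounds
F1 | step 9 | bis-silylated ketene acetal | C12(OCCO1)C[C@]34C[C@@]2(O[Si](C)(C)C(C)(C)C)CC[C@H]3C1=C(O[Si](C)(C)C(C)(C)C)O[C@@H](C=C)[C@@](C)(C(=O)O[Si](C)(C)C(C)(C)C)[C@H]1[C@@H]4C(=O)OC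
F2 | step 9 | bis(silyl ester) | C12(OCCO1)C[C@]34C[C@@]2(O[Si](C)(C)C(C)(C)C)CC[C@H]3[C@@]1(C(=O)O[Si](C)(C)C(C)(C)C)CC=C[C@@](C)(C(=O)O[Si](C)(C)C(C)(C)C)[C@H]1[C@@H]4C(=O)OC
F3 | step 9 | ene diacid | C12(OCCO1)C[C@]34C[C@@]2(O[Si](C)(C)C(C)(C)C)CC[C@H]3[C@@]1(C(=O)O)CC=C[C@@](C)(C(=O)O)[C@H]1[C@@H]4C(=O)OC
F4 | step 9 | saturated diacid | C12(OCCO1)C[C@]34C[C@@]2(O[Si](C)(C)C(C)(C)C)CC[C@H]3[C@@]1(C(=O)O)CCC[C@@](C)(C(=O)O)[C@H]1[C@@H]4C(=O)OC
F5 | step 9 | keto diacid | O=C1C[C@]23C[C@@]1(O[Si](C)(C)C(C)(C)C)CC[C@H]2[C@@]1(C(=O)O)CCC[C@@](C)(C(=O)O)[C@H]1[C@@H]3C(=O)OC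
F6 | step 9 | methylene diacid | C=C1C[C@]23C[C@@]1(O[Si](C)(C)C(C)(C)C)CC[C@H]2[C@@]1(C(=O)O)CCC[C@@](C)(C(=O)O)[C@H]1[C@@H]3C(=O)OC
F7 | step 7 | 10β-H ring A ene 19-oic acid | C=C1C[C@]23C[C@@]1(O[Si](C)(C)C(C)(C)C)CC[C@H]2[C@H]1C=C[C@H](O[Si](CC)(CC)CC)[C@@](C)(C(=O)O)[C@H]1[C@@H]3C(=O)OC
F8 | step 7 | TMSE ester | C=C1C[C@]23C[C@@]1(O[Si](C)(C)C(C)(C)C)CC[C@H]2[C@H]1C=C[C@H](O[Si](CC)(CC)CC)[C@@](C)(C(=O)OCC[Si](C)(C)C)[C@H]1[C@@H]3C(=O)OC
F9 | step 7 | seco-dialdehyde ketone | O=C1C[C@]23C[C@@]1(O[Si](C)(C)C(C)(C)C)CC[C@H]2[C@@H](C=O)[C@@H]([C@](C)(C(=O)OCC[Si](C)(C)C)[C@H](C=O)O[Si](CC)(CC)CC)[C@@H]3C(=O)OC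
F10 | step 7 | lactol aldehyde | O=C1C[C@]23C[C@@]1(O[Si](C)(C)C(C)(C)C)CC[C@H]2[C@H]1C(O)O[C@@H](C=O)[C@@](C)(C(=O)OCC[Si](C)(C)C)[C@H]1[C@@H]3C(=O)OC
F11 | step 7 | lactone aldehyde | O=C1C[C@]23C[C@@]1(O[Si](C)(C)C(C)(C)C)CC[C@H]2[C@H]1C(=O)O[C@@H](C=O)[C@@](C)(C(=O)OCC[Si](C)(C)C)[C@H]1[C@@H]3C(=O)OC
F12 | step 7 | vinyl lactone ketone | O=C1C[C@]23C[C@@]1(O[Si](C)(C)C(C)(C)C)CC[C@H]2[C@H]1C(=O)O[C@@H](C=C)[C@@](C)(C(=O)OCC[Si](C)(C)C)[C@H]1[C@@H]3C(=O)OC
F13 | step 3 | bis-diol | OCC1(O)C[C@]23C[C@@]1(O[Si](C)(C)C(C)(C)C)CC[C@H]2[C@]14C(O)C(O)[C@H](O[Si](CC)(CC)CC)[C@@](C)(C(=O)O4)[C@H]1[C@@H]3C(=O)OC
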